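## Analysis of the target

Pollenitin 8-acetate (17) is a flavonol: a 4H-chromen-4-one (benzo ring A fused to pyranone ring C) with a 4-hydroxyphenyl group (ring B) at C2 and a hydroxyl at C3. Ring A is oxygenated everywhere except C6: a hydroxyl at C5 that is hydrogen-bonded to the C4 carbonyl, a methyl ether at C7, and an acetate at C8 next to the ring oxygen O1. The molecule is flat and has no stereocenter, so the problem is one of regiochemistry and of telling five oxygen functions apart. The aryl acetate is the most fragile group: it does not survive hydroxide, alkoxide or acidic alcohol, so it must go on late and be followed only by neutral chemistry. The 5,8-dioxygenated ring A is a masked hydroquinone that oxidises to the 5,8-quinone in base and air, and in hot strong acid it can isomerise to the 5,6-pattern (Wessely–Moser rearrangement). The difficulty is to build the 3-oxygenated pyranone and then place one acetyl group on O8 while O3, O5 and O4' end up free and O7 methylated. The strategy rests on two features. C4 is a single carbonyl carbon between C4a of ring A and the oxygen-bearing C3, so it can be delivered as carbon monoxide between an aryl halide and a ketone enolate. Without the C8 oxygen, ring A has a mirror plane through C4a and C7, so a 2,6-dioxygenated 4-methoxyphenyl unit closes to the same chromone whichever oxygen becomes O1; C8 is para to the 5-hydroxyl, so its oxygen can be added afterwards.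

## Retrosynthetic reasoning

Target 17 from dibenzyl ether 16. The two O–CH2 bonds at O3 and O4' are cut last. Hydrogenolysis is neutral, so the 8-acetate survives, and O7 is methylated, so the acetyl group has no neighbouring hydroxyl to migrate to. Keeping O3 and O4' benzylated until the end is what leaves only one reactive hydroxyl in the step before.

Acetate 16 from hydroquinone 15. The O8–acyl bond is cut. In 15 the 5-hydroxyl is tied to the C4 carbonyl by a hydrogen bond and is a poor nucleophile, and O3 and O4' are ethers, so the 8-hydroxyl is the only one that acylates under mild conditions.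

Hydroquinone 15 from chromone 13. The C8–O bond is cut, through aryl sulfate 14. An oxygen at C8 is not carried in the ring A building block, because it would destroy the mirror plane and ring closure could then give the 5,6,7- or the 5,7,8-pattern. After ring closure the only free phenol of 13 is the 5-hydroxyl, and C8 is its para position, the position an Elbs oxidation attacks.

Chromone 13 from iodide 4, carbon monoxide 10 and ketone 9. Three bonds are cut: O1–C2, C4–C3 and C4a–C4, through diketones 12 and 11. Cutting on both sides of C4 reduces that carbon to 10. It leaves ring B, C2, C3 and the C3 oxygen together in ketone 9, and ring A as the symmetric iodide 4. A cut at C2–C3 would instead need a ring A ketone that already carries the oxygenated two-carbon chain, which is harder to make. The forward reaction must join an aroylpalladium species to the enolate carbon of 9, and acid must then remove both acetal ethers and close ring C.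

Iodide 4 from bis-ether 2 and from diol 1. The C–I bond is cut, through aryllithium 3. The two methoxymethyl ethers are chosen because together they direct lithiation to the carbon between them and because they fall off in the acid that closes ring C. The methyl ether of 1 becomes the 7-methoxy group of 17 without further steps.

Ketone 9 from Weinreb amide 6 and Grignard reagent 8; 6 from acid chloride 5, and 8 from bromide 7. The aryl–carbonyl bond is cut. The benzyloxy group then arrives with the acyl fragment. Substitution of an α-halo ketone by an alkoxide is avoided, because alkoxides add to the carbonyl group of such ketones and give epoxy ethers.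

## Alternatives that were turned down

Alternative 1: Ring A is disconnected at C4a–C8a and the resulting chain is stored as a pyrone.
- Forward key step: a magnesium alkoxide in its alcohol opens the lactone of 4-hydroxy-6-{(3E)-4-[4-(benzyloxy)phenyl]-2-oxobut-3-en-1-yl}-2H-pyran-2-one A2 to the magnesium chelate of the triketo ester methyl (8E)-9-[4-(benzyloxy)phenyl]-3,5,7-trioxonon-8-enoate A3. The carbanion between its two ketones (future C4a) adds to the ester carbonyl (future C8a), and the Claisen product enolises to the aromatic ring A of chalcone (2E)-3-[4-(benzyloxy)phenyl]-1-(2,4,6-trihydroxyphenyl)prop-2-en-1-one A1.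
- For it: it copies the polyketide folding of chalcone synthase and needs neither a protecting group on ring A nor a transition metal. On these points it is stronger than the chosen route.
- Against it: the key step builds the one ring whose 1,3,5-trioxygenated pattern can be bought (as in 1). A3 can also fold by aldol attack of its C2 carbanion on the C7 ketone, which leads away from A1. A1 still lacks ring C, the C3 oxygen, the 7-O-methyl group, the C8 oxygen and the acetate, and its three phenols are not differentiated. Oxidative closure of a chalcone with two ortho hydroxyls by alkaline peroxide (Algar–Flynn–Oyamada reaction) tends to give aurones, so the C3 oxygen would need a detour through a flavanone and a flavone.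
- Comparison: the chosen key step starts from a bought ring A and delivers ring C with its C3 oxygen in place and protected, three steps from 17. This alternative would need about twice as many steps after its key step.

Alternative 2: C8a–O1, C4a–C4 and O1–C2 are disconnected, back to an aryne and an alkynoic acid.
- Forward key step: fluoride sets the aryne free from 5-methoxy-3-(methoxymethoxy)-2-(trimethylsilyl)phenyl trifluoromethanesulfonate A5. The carboxylate oxygen of 3-[4-(benzyloxy)phenyl]prop-2-ynoic acid A6 adds to the aryne carbon remote from the acetal ether (future C8a). The aryl anion at C4a takes over the acyl group, and the phenoxide so formed adds to the ynone to give 2-[4-(benzyloxy)phenyl]-7-methoxy-5-(methoxymethoxy)-4H-chromen-4-one A4.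
- For it: three bonds and ring C are formed in one mild operation without palladium and without CO gas. It equals the chosen key step in bond count and is stronger in operational simplicity. O5 and O7 are already differentiated.
- Against it: A4 has hydrogen at C3, so the C3 hydroxyl needs a separate late oxidation and then a protecting step before O8 can be acetylated selectively. A5 is unsymmetrical and needs a multistep preparation to place silyl, triflate and two different ethers, against two steps for 4. The phenoxide can close the ynone in the five-membered mode to an aurone. The C8 oxygen is still missing.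
- Comparison: the chosen strategy carries the C3 oxygen in ketone 9 and uses a symmetric iodide, at the price of handling CO and a palladium catalyst.

Alternative 3: Ring C is obtained by ring expansion of a five-membered precursor.
- Forward key step: alkali hydroxide in aqueous alcohol attacks the bromine- and oxygen-bearing ring carbon of 2-bromo-2-{bromo[4-(benzyloxy)phenyl]methyl}-4,6-dihydroxy-1-benzofuran-3(2H)-one A8, the dibromide of aurone (2Z)-2-{[4-(benzyloxy)phenyl]methylidene}-4,6-dihydroxy-1-benzofuran-3(2H)-one A9. The furanone opens to a phenoxide and a 1,2-diketone, the phenoxide displaces the benzylic bromide to form O1–C2, and enolisation gives 2-[4-(benzyloxy)phenyl]-3,5,7-trihydroxy-4H-chromen-4-one A7 (Auwers synthesis).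
- For it: it is classical, cheap and metal-free, and like the chosen route it delivers ring C together with the C3 oxygen. On cost and simplicity of reagents it is stronger.
- Against it: A9 and A8 carry free phenols on a 1,3,5-trioxygenated ring, which the halogen substitutes in competition with addition to the exocyclic double bond. The benzylic bromide of A8 is para to an alkoxy group and ionises easily, which diverts the ring expansion. A7 has three free hydroxyls: methylation at O7 competes with O3, and O3 must be masked before the C8 oxidation and the acetylation.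
- Comparison: chromone 13 leaves the chosen key step with exactly one free hydroxyl, the one that directs the Elbs oxidation. A7 would need extra protecting-group steps to reach that state.

Key step: step 5

Remark on the chemistry: compounds 11 and 12 contain one stereocenter (the carbon between the two carbonyl groups). It forms racemic, is configurationally labile and becomes the sp2 carbon C3 of 13, so no stereocontrol is needed anywhere in the route.

## Route

Step 1
Reactants: 1 5-methoxyresorcinol (5-methoxybenzene-1,3-diol)
Product: 2 1-methoxy-3,5-bis(methoxymethoxy)benzene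
Conditions: NaH, MOMCl, DMF, 0 °C to rt
Reagents that add atoms: chloromethyl methyl ether (MOMCl), COCCl
Why: Williamson etherification of both phenoxides by the hard chloromethyl ether; the MOM group is chosen because it directs the lithiation of step 2 and is removed by the acid that closes ring C in step 5.

Step 2
Reactants: 2 1-methoxy-3,5-bis(methoxymethoxy)benzene
Product: 4 2-iodo-5-methoxy-1,3-bis(methoxymethoxy)benzene, via aryllithium 3 (not isolated)
Conditions: n-BuLi, THF, 0 °C; then I2, −78 °C to rt
Reagents that add atoms: iodine, II
Why: Directed ortho-metalation: C2 of 2 lies between two MOM ethers, each able to chelate lithium, so it should be deprotonated in preference to C4 and C6, which have one MOM ether and one weaker methyl ether as neighbours; iodinolysis of aryllithium 3 then gives the iodide.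

Step 3
Reactants: 5 (benzyloxy)acetyl chloride
Product: 6 2-(benzyloxy)-N-methoxy-N-methylacetamide
Conditions: MeNHOMe·HCl, K2CO3, CH2Cl2/H2O, 0 °C to rt
Reagents that add atoms: N,O-dimethylhydroxylamine hydrochloride, CNOC.Cl
Why: Schotten–Baumann N-acylation of the hydroxylamine by the acid chloride; the carbonate takes up both equivalents of HCl.

Step 4
Reactants: 7 1-(benzyloxy)-4-bromobenzene; 6 2-(benzyloxy)-N-methoxy-N-methylacetamide
Product: 9 2-(benzyloxy)-1-[4-(benzyloxy)phenyl]ethan-1-one, via Grignard reagent 8 (not isolated)
Conditions: Mg, THF, reflux; then 6, THF, 0 °C; aq. HCl (1 M), 0 °C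
Reagents that add atoms: none
Why: Weinreb ketone synthesis: Grignard reagent 8 adds only once to amide 6 because the tetrahedral adduct is held as a five-membered magnesium chelate until the acidic quench; the α-benzyloxy group arrives with the acyl fragment, so no substitution on an α-halo ketone is needed.

Step 5
Reactants: 4 2-iodo-5-methoxy-1,3-bis(methoxymethoxy)benzene; 10 carbon monoxide; 9 2-(benzyloxy)-1-[4-(benzyloxy)phenyl]ethan-1-one
Product: 13 3-(benzyloxy)-2-[4-(benzyloxy)phenyl]-5-hydroxy-7-methoxy-4H-chromen-4-one, via bis-MOM diketone 11 (not isolated), via dihydroxy diketone 12 (not isolated)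
Conditions: Pd(OAc)2 (5 mol %), Xantphos (6 mol %), NaN(SiMe3)2 (2.2 equiv.), CO (1 atm), dioxane, 80 °C; then HCl, MeOH, 60 °C
Reagents that add atoms: carbon monoxide (compound 10), [C-]#[O+]
Why: Pd(OAc)2 is reduced in the flask to zerovalent palladium, which inserts into the C–I bond of 4; CO (10) then inserts into the aryl–palladium bond and gives an aroylpalladium iodide carried by the wide-bite-angle diphosphine. The sodium enolate of 9 replaces iodide on palladium and reductive elimination at carbon forms C4–C3, the C4a–C4 bond having been formed by the CO insertion; diketone 11 is more acidic than 9 and is deprotonated at once by the second equivalent of base, which shields it from further reaction. The closest known reaction type is the palladium-catalysed carbonylative α-arylation of aryl alkyl ketones by aryl iodides to 1,3-diketones, and the second stage is the acid cyclodehydration of an o-hydroxyaryl 1,3-diketone that ends a Baker–Venkataraman flavone synthesis. Methanolic HCl cleaves both MOM acetals to give 12; one phenol adds to the ring B ketone in a 6-exo-trig closure to a 2-hydroxychromanone, and acid-catalysed loss of water forms O1–C2 as part of pyranone ring C. No stereocenter is created: the benzyloxy-bearing carbon of 11 and 12 is racemic and becomes the sp2 carbon C3 of 13. The step needs carbonylation to outrun direct α-arylation and the enolate to be acylated at carbon and not at oxygen; the two ortho MOM-oxy groups of 4 slow direct aryl–enolate coupling and speed CO insertion, and the chelating phosphine favours C–C reductive elimination from the acyl complex. Ring closure has no regiochemical choice, because 12 has a mirror plane through C4a and C7 so that either phenol gives the same chromone, and only the ring B ketone can be reached in a six-membered closure.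

Step 6
Reactants: 13 3-(benzyloxy)-2-[4-(benzyloxy)phenyl]-5-hydroxy-7-methoxy-4H-chromen-4-one
Product: 15 3-(benzyloxy)-2-[4-(benzyloxy)phenyl]-5,8-dihydroxy-7-methoxy-4H-chromen-4-one, via potassium aryl sulfate 14 (not isolated)
Conditions: K2S2O8, aq. KOH, pyridine, 15–20 °C; then aq. HCl (2 M), Na2SO3, 70 °C
Reagents that add atoms: potassium peroxodisulfate (K2S2O8), [K+].[K+].[O-]S(=O)(=O)OOS(=O)(=O)[O-]
Why: Elbs persulfate oxidation: the 5-phenoxide attacks a peroxide oxygen of the peroxodisulfate through its para carbon C8 (the ortho carbon C6 is the minor site) and gives aryl sulfate 14, whose S–O bond is hydrolysed by warm dilute acid while Na2SO3 keeps hydroquinone 15 from oxidising to the quinone. Compound 13 has no other free phenol, so rings B and C are not attacked.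

Step 7
Reactants: 15 3-(benzyloxy)-2-[4-(benzyloxy)phenyl]-5,8-dihydroxy-7-methoxy-4H-chromen-4-one
Product: 16 3-(benzyloxy)-2-[4-(benzyloxy)phenyl]-5-hydroxy-7-methoxy-4-oxo-4H-chromen-8-yl acetate
Conditions: Ac2O (1.05 equiv.), pyridine, CH2Cl2, 0 °C, argon
Reagents that add atoms: acetic anhydride, CC(=O)OC(C)=O
Why: Chemoselective O-acylation: the 5-hydroxyl is locked in a hydrogen bond to the C4 carbonyl and is a poor nucleophile, so one equivalent of anhydride at 0 °C should acylate only the free 8-hydroxyl; exclusion of air prevents quinone formation.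

Step 8
Reactants: 16 3-(benzyloxy)-2-[4-(benzyloxy)phenyl]-5-hydroxy-7-methoxy-4-oxo-4H-chromen-8-yl acetate
Product: 17 pollenitin 8-acetate (3,5-dihydroxy-2-(4-hydroxyphenyl)-7-methoxy-4-oxo-4H-chromen-8-yl acetate)
Conditions: H2 (1 atm), Pd/C (10 %), EtOAc/THF, rt
Reagents that add atoms: none
Why: Catalytic hydrogenolysis of both benzyl ethers under neutral conditions; the acetate has no free neighbouring hydroxyl to migrate to, the non-alcoholic solvent prevents transesterification, and the conjugated C2–C3 double bond of the flavonol is not reduced at 1 atm.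

## Compound list

1 | 5-methoxyresorcinol (5-methoxybenzene-1,3-diol) | COc1cc(O)cc(O)c1 | starting material
2 | 1-methoxy-3,5-bis(methoxymethoxy)benzene | COCOc1cc(OC)cc(OCOC)c1 | intermediate
3 | [4-methoxy-2,6-bis(methoxymethoxy)phenyl]lithium | [Li]c1c(OCOC)cc(OC)cc1OCOC | intermediate (not isolated)
4 | 2-iodo-5-methoxy-1,3-bis(methoxymethoxy)benzene | COCOc1cc(OC)cc(OCOC)c1I | intermediate
5 | (benzyloxy)acetyl chloride | O=C(Cl)COCc1ccccc1 | starting material
6 | 2-(benzyloxy)-N-methoxy-N-methylacetamide | CON(C)C(=O)COCc1ccccc1 | intermediate
7 | 1-(benzyloxy)-4-bromobenzene | Brc1ccc(OCc2ccccc2)cc1 | starting material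
8 | [4-(benzyloxy)phenyl]magnesium bromide | Br[Mg]c1ccc(OCc2ccccc2)cc1 | intermediate (not isolated)
9 | 2-(benzyloxy)-1-[4-(benzyloxy)phenyl]ethan-1-one | O=C(COCc1ccccc1)c1ccc(OCc2ccccc2)cc1 | intermediate
10 | carbon monoxide | [C-]#[O+] | starting material
11 | 2-(benzyloxy)-1-[4-(benzyloxy)phenyl]-3-[4-methoxy-2,6-bis(methoxymethoxy)phenyl]propane-1,3-dione (racemic) | COCOc1cc(OC)cc(OCOC)c1C(=O)C(OCc1ccccc1)C(=O)c1ccc(OCc2ccccc2)cc1 | intermediate (not isolated)
12 | 2-(benzyloxy)-1-[4-(benzyloxy)phenyl]-3-(2,6-dihydroxy-4-methoxyphenyl)propane-1,3-dione (racemic) | COc1cc(O)c(C(=O)C(OCc2ccccc2)C(=O)c2ccc(OCc3ccccc3)cc2)c(O)c1 | intermediate (not isolated)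
13 | 3-(benzyloxy)-2-[4-(benzyloxy)phenyl]-5-hydroxy-7-methoxy-4H-chromen-4-one | COc1cc(O)c2c(=O)c(OCc3ccccc3)c(-c3ccc(OCc4ccccc4)cc3)oc2c1 | intermediate
14 | potassium 3-(benzyloxy)-2-[4-(benzyloxy)phenyl]-5-hydroxy-7-methoxy-4-oxo-4H-chromen-8-yl sulfate | COc1cc(O)c2c(=O)c(OCc3ccccc3)c(-c3ccc(OCc4ccccc4)cc3)oc2c1OS(=O)(=O)[O-].[K+] | intermediate (not isolated)
15 | 3-(benzyloxy)-2-[4-(benzyloxy)phenyl]-5,8-dihydroxy-7-methoxy-4H-chromen-4-one | COc1cc(O)c2c(=O)c(OCc3ccccc3)c(-c3ccc(OCc4ccccc4)cc3)oc2c1O | intermediate
16 | 3-(benzyloxy)-2-[4-(benzyloxy)phenyl]-5-hydroxy-7-methoxy-4-oxo-4H-chromen-8-yl acetate | COc1cc(O)c2c(=O)c(OCc3ccccc3)c(-c3ccc(OCc4ccccc4)cc3)oc2c1OC(C)=O | intermediate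
17 | pollenitin 8-acetate (3,5-dihydroxy-2-(4-hydroxyphenyl)-7-methoxy-4-oxo-4H-chromen-8-yl acetate) | COc1cc(O)c2c(=O)c(O)c(-c3ccc(O)cc3)oc2c1OC(C)=O | target

## Step count and risks

Total step count: 8. Longest linear sequence: 6 steps (steps 1, 2, 5, 6, 7, 8); steps 3 and 4 form a two-step branch that joins at step 5.

Least certain steps:

Step 5 (key step). Most likely failures: acylation of the enolate at oxygen instead of carbon; direct α-arylation without CO uptake; slow oxidative addition at the doubly ortho-substituted, electron-rich iodide, ending in proto-deiodination; interception of the aroylpalladium species by the amide base. The α-benzyloxy enolate is more stabilised and more hindered than the simple ketone enolates this reaction is usually run with.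
Fallback: stoichiometric acyl transfer, with C4 coming from carbon dioxide. It sets out from aryllithium 3 (generated from 2 as in step 2) and ketone 9, and returns to the route at chromone 13. Aryllithium 3 is quenched with CO2 at −78 °C and acidified to pH 4 to give 4-methoxy-2,6-bis(methoxymethoxy)benzoic acid F1. 1,1'-Carbonyldiimidazole in THF converts it into the acyl imidazole 1-[4-methoxy-2,6-bis(methoxymethoxy)benzoyl]-1H-imidazole F2. Ketone 9 is deprotonated with LiN(SiMe3)2 (2.2 equiv., THF, −78 °C) and acylated at carbon by F2 (crossed Claisen condensation) to give diketone 11, now isolated. Methanolic HCl converts 11 through 12 into 13, as in the second stage of step 5.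

Step 2. Most likely failure: competing deprotonation at C4 or C6, between a MOM ether and the methyl ether, giving a regioisomeric iodide that is hard to separate.
Fallback: a ring A partner with threefold symmetry, with the 7-O-methyl group added after ring closure. Compounds 1 to 4 are set aside; the fallback sets out from ketone 9 and carbon monoxide 10 and returns at chromone 13. Benzene-1,3,5-triol F3 (bought) is converted with NaH and MOMCl into 1,3,5-tris(methoxymethoxy)benzene F4, whose three ring positions are equivalent. N-Iodosuccinimide in MeCN gives 2-iodo-1,3,5-tris(methoxymethoxy)benzene F5. Under the conditions of step 5, F5, 10 and 9 should give 2-(benzyloxy)-1-[4-(benzyloxy)phenyl]-3-[2,4,6-tris(methoxymethoxy)phenyl]propane-1,3-dione F6, then 2-(benzyloxy)-1-[4-(benzyloxy)phenyl]-3-(2,4,6-trihydroxyphenyl)propane-1,3-dione F7 after acetal cleavage, and then 3-(benzyloxy)-2-[4-(benzyloxy)phenyl]-5,7-dihydroxy-4H-chromen-4-one F8. MeI (1.05 equiv.) and K2CO3 in acetone methylate only the acidic, non-chelated 7-hydroxyl of F8 and give 13.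

Step 6. Most likely failures: incomplete conversion because the potassium phenoxide of 13 dissolves poorly in the aqueous medium; further oxidation of the hydroquinone product; opening of the pyranone by hydroxide; ring opening and reclosure of ring A during the acid stage, which would isomerise the substitution pattern.
Fallback: halogenation, borylation and oxidation on a fully etherified ring A. It sets out from chromone 13 and returns at target 17, bypassing 15 and 16. The 5-hydroxyl is benzylated (BnBr, K2CO3, DMF, 70 °C) to give 3,5-bis(benzyloxy)-2-[4-(benzyloxy)phenyl]-7-methoxy-4H-chromen-4-one F9. N-Iodosuccinimide with catalytic CF3CO2H in MeCN should iodinate ring A at C8, between the methoxy group and O1, giving 3,5-bis(benzyloxy)-2-[4-(benzyloxy)phenyl]-8-iodo-7-methoxy-4H-chromen-4-one F10. Miyaura borylation (B2pin2, Pd(dppf)Cl2, KOAc, dioxane, 90 °C) gives 3,5-bis(benzyloxy)-2-[4-(benzyloxy)phenyl]-7-methoxy-8-(4,4,5,5-tetramethyl-1,3,2-dioxaborolan-2-yl)-4H-chromen-4-one F11. Oxidation with NaBO3·4H2O in THF/H2O gives 3,5-bis(benzyloxy)-2-[4-(benzyloxy)phenyl]-8-hydroxy-7-methoxy-4H-chromen-4-one F12. Ac2O and pyridine acetylate its only hydroxyl to give 3,5-bis(benzyloxy)-2-[4-(benzyloxy)phenyl]-7-methoxy-4-oxo-4H-chromen-8-yl acetate F13. Hydrogenolysis of the three benzyl ethers (H2, Pd/C, EtOAc/THF) gives 17.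

Step 7. Most likely failures: acetylation spilling over to the 5-hydroxyl, and air oxidation of the 5,8-hydroquinone in the basic medium before it is acylated.
Fallback: protection of the 5-hydroxyl by chelation instead of reliance on rate differences. It sets out from hydroquinone 15 and returns at acetate 16. Compound 15 is warmed to 60 °C in Ac2O with boroacetic anhydride, B(OAc)3, made from B(OH)3 and Ac2O. The 5-hydroxyl and the C4 carbonyl are tied up in a six-membered boron chelate while the 8-hydroxyl is acetylated, giving the diacetoxyboron O4,O5-chelate of 3-(benzyloxy)-2-[4-(benzyloxy)phenyl]-5-hydroxy-7-methoxy-4-oxo-4H-chromen-8-yl acetate F14. Stirring with cold water hydrolyses the boron chelate and leaves 16 with its 5-hydroxyl free.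

## Further compounds

F1 | step 5 | 4-methoxy-2,6-bis(methoxymethoxy)benzoic acid | COCOc1cc(OC)cc(OCOC)c1C(=O)O
F2 | step 5 | 1-[4-methoxy-2,6-bis(methoxymethoxy)benzoyl]-1H-imidazole | COCOc1cc(OC)cc(OCOC)c1C(=O)n1ccnc1
F3 | step 2 | benzene-1,3,5-triol (bought starting material of the fallback) | Oc1cc(O)cc(O)c1
F4 | step 2 | 1,3,5-tris(methoxymethoxy)benzene | COCOc1cc(OCOC)cc(OCOC)c1
F5 | step 2 | 2-iodo-1,3,5-tris(methoxymethoxy)benzene | COCOc1cc(OCOC)c(I)c(OCOC)c1
F6 | step 2 | 2-(benzyloxy)-1-[4-(benzyloxy)phenyl]-3-[2,4,6-tris(methoxymethoxy)phenyl]propane-1,3-dione (racemic) | COCOc1cc(OCOC)c(C(=O)C(OCc2ccccc2)C(=O)c2ccc(OCc3ccccc3)cc2)c(OCOC)c1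
F7 | step 2 | 2-(benzyloxy)-1-[4-(benzyloxy)phenyl]-3-(2,4,6-trihydroxyphenyl)propane-1,3-dione (racemic) | Oc1cc(O)c(C(=O)C(OCc2ccccc2)C(=O)c2ccc(OCc3ccccc3)cc2)c(O)c1
F8 | step 2 | 3-(benzyloxy)-2-[4-(benzyloxy)phenyl]-5,7-dihydroxy-4H-chromen-4-one | Oc1cc(O)c2c(=O)c(OCc3ccccc3)c(-c3ccc(OCc4ccccc4)cc3)oc2c1
F9 | step 6 | 3,5-bis(benzyloxy)-2-[4-(benzyloxy)phenyl]-7-methoxy-4H-chromen-4-one | COc1cc(OCc2ccccc2)c2c(=O)c(OCc3ccccc3)c(-c3ccc(OCc4ccccc4)cc3)oc2c1
F10 | step 6 | 3,5-bis(benzyloxy)-2-[4-(benzyloxy)phenyl]-8-iodo-7-methoxy-4H-chromen-4-one | COc1cc(OCc2ccccc2)c2c(=O)c(OCc3ccccc3)c(-c3ccc(OCc4ccccc4)cc3)oc2c1I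
F11 | step 6 | 3,5-bis(benzyloxy)-2-[4-(benzyloxy)phenyl]-7-methoxy-8-(4,4,5,5-tetramethyl-1,3,2-dioxaborolan-2-yl)-4H-chromen-4-one | COc1cc(OCc2ccccc2)c2c(=O)c(OCc3ccccc3)c(-c3ccc(OCc4ccccc4)cc3)oc2c1B1OC(C)(C)C(C)(C)O1
F12 | step 6 | 3,5-bis(benzyloxy)-2-[4-(benzyloxy)phenyl]-8-hydroxy-7-methoxy-4H-chromen-4-one | COc1cc(OCc2ccccc2)c2c(=O)c(OCc3ccccc3)c(-c3ccc(OCc4ccccc4)cc3)oc2c1O
F13 | step 6 | 3,5-bis(benzyloxy)-2-[4-(benzyloxy)phenyl]-7-methoxy-4-oxo-4H-chromen-8-yl acetate | COc1cc(OCc2ccccc2)c2c(=O)c(OCc3ccccc3)c(-c3ccc(OCc4ccccc4)cc3)oc2c1OC(C)=O
F14 | step 7 | diacetoxyboron O4,O5-chelate of 3-(benzyloxy)-2-[4-(benzyloxy)phenyl]-5-hydroxy-7-methoxy-4-oxo-4H-chromen-8-yl acetate | COc1cc2c3c(c1OC(C)=O)OC(-c1ccc(OCc4ccccc4)cc1)=C(OCc1ccccc1)C3=[O+][B-](OC(C)=O)(OC(C)=O)O2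
A1 | alternative 1 | (2E)-3-[4-(benzyloxy)phenyl]-1-(2,4,6-trihydroxyphenyl)prop-2-en-1-one | O=C(/C=C/c1ccc(OCc2ccccc2)cc1)c1c(O)cc(O)cc1O
A2 | alternative 1 | 4-hydroxy-6-{(3E)-4-[4-(benzyloxy)phenyl]-2-oxobut-3-en-1-yl}-2H-pyran-2-one | O=C(Cc1cc(O)cc(=O)o1)/C=C/c1ccc(OCc2ccccc2)cc1
A3 | alternative 1 | methyl (8E)-9-[4-(benzyloxy)phenyl]-3,5,7-trioxonon-8-enoate | COC(=O)CC(=O)CC(=O)CC(=O)/C=C/c1ccc(OCc2ccccc2)cc1
A4 | alternative 2 | 2-[4-(benzyloxy)phenyl]-7-methoxy-5-(methoxymethoxy)-4H-chromen-4-one | COCOc1cc(OC)cc2oc(-c3ccc(OCc4ccccc4)cc3)cc(=O)c12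
A5 | alternative 2 | 5-methoxy-3-(methoxymethoxy)-2-(trimethylsilyl)phenyl trifluoromethanesulfonate | COCOc1cc(OC)cc(OS(=O)(=O)C(F)(F)F)c1[Si](C)(C)C
A6 | alternative 2 | 3-[4-(benzyloxy)phenyl]prop-2-ynoic acid | OC(=O)C#Cc1ccc(OCc2ccccc2)cc1
A7 | alternative 3 | 2-[4-(benzyloxy)phenyl]-3,5,7-trihydroxy-4H-chromen-4-one | Oc1cc(O)c2c(=O)c(O)c(-c3ccc(OCc4ccccc4)cc3)oc2c1
A8 | alternative 3 | 2-bromo-2-{bromo[4-(benzyloxy)phenyl]methyl}-4,6-dihydroxy-1-benzofuran-3(2H)-one (racemic mixture of diastereomers) | O=C1c2c(O)cc(O)cc2OC1(Br)C(Br)c1ccc(OCc2ccccc2)cc1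
A9 | alternative 3 | (2Z)-2-{[4-(benzyloxy)phenyl]methylidene}-4,6-dihydroxy-1-benzofuran-3(2H)-one | O=C1c2c(O)cc(O)cc2O/C1=C\c1ccc(OCc2ccccc2)cc1
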